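**Plan**
- Retrosynthesis: remove the phenol silyl group; trace the C4' methyl back to CO2Me (a helper at a higher oxidation level); cut the side-chain bond C4'–C5' in a retro-ene sense into homoallylic alcohol 5 and chromenyl 2-alkynoate 19; cut 19 at the pyran C3=C4 (metathesis) and at O1–C2 (allylic etherification); 5 goes back to geraniol. Side-chain atoms are numbered 1'–13' outward from chromene C2.
- Enabling feature: the acyclic skipped diene C8'(OH)(CH3)–C7'H=C6'H–C5'H2–C4'(CH3)=C3'H. It is the imprint of a terminal alkene adding, with transposition, its CH2 carbon and an allylic hydrogen cis across an alkyne; the chromene ring is a spectator.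
- Forward: the chain half is made from geraniol (steps 1–4); the pyran ring is closed on the phenol by metathesis before the union (steps 5–13); the ruthenium-catalysed alkene–alkyne coupling joins the halves (step 14); CO2Me is reduced to CH3 (steps 15–16); desilylation ends the route (step 17).
- Stereochemistry: C8' (S) comes from the Sharpless epoxidation of geraniol and is never touched again; C2 (S) comes from the ligand-controlled palladium O-allylation; 6'E and 3'E come from the mechanism of the coupling.

Key step: step 14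

Assumption: the route is written for whichever enantiomer of the DACH-phenyl Trost ligand gives the (S)-ether in step 12.

**Route**

Step 1
Reactants: 1 geraniol
Product: 2 (2S,3S)-2,3-epoxygeraniol
Conditions: Ti(OiPr)4 (5 mol%), L-(+)-diethyl tartrate (6 mol%), t-BuOOH, 4 Å MS, CH2Cl2, −20 °C
Reagents that add atoms: tert-butyl hydroperoxide, CC(C)(C)OO
Why: Sharpless asymmetric epoxidation, in which the titanium–L-(+)-tartrate complex delivers oxygen to one face of the hydroxyl-bearing 2,3-alkene only and so sets both centres as (2S,3S).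

Step 2
Reactants: 2 (2S,3S)-2,3-epoxygeraniol
Product: 3 (2R,3S)-3-methyl-3-(4-methylpent-3-en-1-yl)oxirane-2-carbaldehyde
Conditions: TEMPO (10 mol%), PhI(OAc)2, CH2Cl2, rt
Reagents that add atoms: none
Why: TEMPO/oxoammonium oxidation of a primary alcohol to the aldehyde under near-neutral conditions that should leave the epoxide, the trisubstituted alkene and both stereocentres untouched (the descriptor at C2 changes by priority only).

Step 3
Reactants: 3 (2R,3S)-3-methyl-3-(4-methylpent-3-en-1-yl)oxirane-2-carbaldehyde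
Product: 4 (2S,3S)-2-methyl-2-(4-methylpent-3-en-1-yl)-3-vinyloxirane
Conditions: Ph3PCH3Br, NaHMDS, THF, −78 → 0 °C
Reagents that add atoms: methyltriphenylphosphonium bromide, C[P+](c1ccccc1)(c1ccccc1)c1ccccc1.[Br-]
Why: Wittig methylenation with the non-stabilised ylide at low temperature should convert CHO into vinyl without opening the epoxide or epimerising the adjacent carbon.

Step 4
Reactants: 4 (2S,3S)-2-methyl-2-(4-methylpent-3-en-1-yl)-3-vinyloxirane
Product: 5 (4S)-4,8-dimethylnona-1,7-dien-4-ol
Conditions: Pd2(dba)3·CHCl3 (2.5 mol%), n-Bu3P (10 mol%), HCO2H, Et3N, dioxane, rt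
Reagents that add atoms: none
Why: Tsuji-type palladium-catalysed hydrogenolysis of an alkenyloxirane with formate, in which the π-allyl-palladium hydride should deliver hydrogen to the internal allyl terminus to give the terminal alkene while the tertiary C–O stereocentre is not involved and stays S.

Step 5
Reactants: 6 2-methylhydroquinone
Product: 7 4-[(tert-butyldimethylsilyl)oxy]-2-methylphenol
Conditions: TBSCl (1.0 equiv), imidazole, DMF, 0 °C
Reagents that add atoms: tert-butyldimethylsilyl chloride, CC(C)(C)[Si](C)(C)Cl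
Why: Silyl ether formation is expected to favour the hydroxyl that is not flanked by the ring methyl group; the regioisomer and the bis-ether are removed by chromatography.

Step 6
Reactants: 7 4-[(tert-butyldimethylsilyl)oxy]-2-methylphenol
Product: 9 5-[(tert-butyldimethylsilyl)oxy]-2-hydroxy-3-methylbenzaldehyde, via hydroxymethylphenol 8 (not isolated)
Conditions: MgCl2, Et3N, (CH2O)n, MeCN, reflux
Reagents that add atoms: paraformaldehyde (as formaldehyde), C=O
Why: Casnati–Skattebøl ortho-formylation, in which the magnesium phenoxide directs formaldehyde to the only free ortho position and a second formaldehyde oxidises the benzylic alkoxide by hydride transfer.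

Step 7
Reactants: 9 5-[(tert-butyldimethylsilyl)oxy]-2-hydroxy-3-methylbenzaldehyde
Product: 10 4-[(tert-butyldimethylsilyl)oxy]-2-ethenyl-6-methylphenol
Conditions: Ph3PCH3Br (2.5 equiv), NaHMDS (2.4 equiv), THF, 0 °C → rt
Reagents that add atoms: methyltriphenylphosphonium bromide, C[P+](c1ccccc1)(c1ccccc1)c1ccccc1.[Br-]
Why: Wittig methylenation of a salicylaldehyde with excess ylide (one equivalent is held by the phenol) should give the 2-vinylphenol, which is used promptly.

Step 8
Reactants: 11 geranyl acetate
Product: 12 (2E)-5-(3,3-dimethyloxiran-2-yl)-3-methylpent-2-en-1-yl acetate (racemic epoxide)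
Conditions: mCPBA (1.0 equiv), CH2Cl2, 0 °C
Reagents that add atoms: 3-chloroperbenzoic acid, OOC(=O)c1cccc(Cl)c1
Why: Prilezhaev epoxidation should occur at the electron-rich 6,7-alkene before the 2,3-alkene deactivated by the allylic acetate; the racemic epoxide carbon is removed in step 9.

Step 9
Reactants: 12 (2E)-5-(3,3-dimethyloxiran-2-yl)-3-methylpent-2-en-1-yl acetate
Product: 14 (2E)-3-methyl-6-oxohex-2-en-1-yl acetate, via acetoxy diol 13 (not isolated)
Conditions: H5IO6, THF/H2O, 0 °C
Reagents that add atoms: water, O (opens the epoxide to diol 13)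
Why: Acid-mediated epoxide hydrolysis followed by Malaprade glycol cleavage should give the aldehyde with loss of acetone and leave the E alkene and the acetate intact.

Step 10
Reactants: 14 (2E)-3-methyl-6-oxohex-2-en-1-yl acetate
Product: 16 (2E)-3-methylhept-2-en-6-yn-1-ol, via enynyl acetate 15 (not isolated)
Conditions: dimethyl (1-diazo-2-oxopropyl)phosphonate, K2CO3, MeOH, rt
Reagents that add atoms: dimethyl (1-diazo-2-oxopropyl)phosphonate, COP(=O)(OC)C(=[N+]=[N-])C(C)=O
Why: Ohira–Bestmann (Seyferth–Gilbert) homologation converts the aldehyde into the terminal alkyne, and the K2CO3/MeOH medium should also methanolyse the acetate.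

Step 11
Reactants: 16 (2E)-3-methylhept-2-en-6-yn-1-ol
Product: 17 methyl (6E)-8-[(methoxycarbonyl)oxy]-6-methyloct-6-en-2-ynoate
Conditions: n-BuLi (2.1 equiv), THF, −78 °C; ClCO2Me (2.5 equiv), −78 → 0 °C
Reagents that add atoms: methyl chloroformate, COC(=O)Cl
Why: Acylation of the dilithio species (alkoxide and acetylide) with methyl chloroformate should install the allylic methyl carbonate and the 2-alkynoate in one operation.

Step 12
Reactants: 10 4-[(tert-butyldimethylsilyl)oxy]-2-ethenyl-6-methylphenol; 17 methyl (6E)-8-[(methoxycarbonyl)oxy]-6-methyloct-6-en-2-ynoate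
Product: 18 methyl (6S)-6-{4-[(tert-butyldimethylsilyl)oxy]-2-ethenyl-6-methylphenoxy}-6-methyloct-7-en-2-ynoate
Conditions: Pd2(dba)3·CHCl3 (2 mol%), DACH-phenyl Trost ligand (6 mol%; enantiomer chosen for the configuration of 18), CH2Cl2, rt
Reagents that add atoms: none
Why: Trost asymmetric allylic alkylation of a phenol, in which ionisation of the carbonate gives a 1,1-disubstituted π-allyl-palladium complex and the phenoxide should attack its more substituted terminus inside the chiral pocket, so the ligand sets the (S)-configured tertiary ether carbon.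

Step 13
Reactants: 18 methyl (6S)-6-{4-[(tert-butyldimethylsilyl)oxy]-2-ethenyl-6-methylphenoxy}-6-methyloct-7-en-2-ynoate
Product: 19 methyl 5-[(2S)-6-[(tert-butyldimethylsilyl)oxy]-2,8-dimethyl-2H-chromen-2-yl]pent-2-ynoate
Conditions: Grubbs II (5 mol%), CH2Cl2, 40 °C
Reagents that add atoms: none
Why: Ring-closing metathesis of the styrene and the vinyl group on the quaternary carbon should close the 2H-pyran ring with loss of ethene, without touching the C–O stereocentre, the internal electron-poor alkyne being a poor metathesis partner.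

Step 14
Reactants: 19 methyl 5-[(2S)-6-[(tert-butyldimethylsilyl)oxy]-2,8-dimethyl-2H-chromen-2-yl]pent-2-ynoate; 5 (4S)-4,8-dimethylnona-1,7-dien-4-ol
Product: 20 methyl (2Z)-5-[(2S)-6-[(tert-butyldimethylsilyl)oxy]-2,8-dimethyl-2H-chromen-2-yl]-2-[(2E,4S)-4-hydroxy-4,8-dimethylnona-2,7-dien-1-yl]pent-2-enoate
Conditions: [CpRu(MeCN)3]PF6 (10 mol%), 5 (1.5 equiv), acetone, rt
Reagents that add atoms: none
Why: Ruthenium-catalysed alkene–alkyne coupling (Trost's formal Alder-ene reaction): CpRu+ binds the terminal alkene of 5 and the alkyne of 19, oxidative cyclisation gives a ruthenacyclopentene in which the alkene CH2 terminus is bonded to the ester-bearing alkyne carbon, and β-hydride elimination from the allylic CH2 next to the carbinol followed by C–H reductive elimination releases the 1,4-diene. The closest precedent is the coupling of 2-alkynoates with monosubstituted alkenes, which alkylates the α-carbon of the alkynoate. No ring is closed and no stereocentre is formed or touched; both new alkene geometries follow from the mechanism, the migrated alkene being E and the hydrogen and the allyl group being delivered cis across the alkyne, which places the ester cis to the chromenylethyl chain (2Z, the arrangement that becomes 3'E once CO2Me is reduced to CH3). The step needs regioselectivity at the alkyne, secured by the ester (a plain methyl alkyne would offer no bias), linear coupling at the unsubstituted alkene carbon, and chemoselectivity for the one monosubstituted alkene, secured because the trisubstituted alkene does not bind and the chromene C3=C4 alkene has no allylic hydrogen to transfer (C2 is quaternary).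

Step 15
Reactants: 20 methyl (2Z)-5-[(2S)-6-[(tert-butyldimethylsilyl)oxy]-2,8-dimethyl-2H-chromen-2-yl]-2-[(2E,4S)-4-hydroxy-4,8-dimethylnona-2,7-dien-1-yl]pent-2-enoate
Product: 21 (2Z,4E,6S)-2-{3-[(2S)-6-[(tert-butyldimethylsilyl)oxy]-2,8-dimethyl-2H-chromen-2-yl]propylidene}-6,10-dimethylundeca-4,9-diene-1,6-diol
Conditions: DIBAL-H (3.5 equiv), CH2Cl2, −78 → −20 °C; Rochelle salt
Reagents that add atoms: none
Why: DIBAL-H 1,2-reduction of the α,β-unsaturated ester should give the primary allylic alcohol without touching the alkenes, the aryl silyl ether or the alkene geometry.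

Step 16
Reactants: 21 (2Z,4E,6S)-2-{3-[(2S)-6-[(tert-butyldimethylsilyl)oxy]-2,8-dimethyl-2H-chromen-2-yl]propylidene}-6,10-dimethylundeca-4,9-diene-1,6-diol
Product: 23 (2S)-6-[(tert-butyldimethylsilyl)oxy]-2-[(3E,6E,8S)-8-hydroxy-4,8,12-trimethyltrideca-3,6,11-trien-1-yl]-2,8-dimethyl-2H-chromene, via allylic mesylate 22 (not isolated)
Conditions: MsCl (1.1 equiv), Et3N, THF, −40 °C; then LiEt3BH (4 equiv), −40 → 0 °C
Reagents that add atoms: methanesulfonyl chloride, CS(=O)(=O)Cl (atoms present only in 22)
Why: Selective mesylation of the primary allylic hydroxyl in the presence of the hindered tertiary one, then direct SN2 hydride displacement with Super-Hydride, should turn CH2OH into CH3 without allylic transposition or loss of alkene geometry.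

Step 17
Reactants: 23 (2S)-6-[(tert-butyldimethylsilyl)oxy]-2-[(3E,6E,8S)-8-hydroxy-4,8,12-trimethyltrideca-3,6,11-trien-1-yl]-2,8-dimethyl-2H-chromene
Product: 24 (2S)-2-[(3E,6E,8S)-8-hydroxy-4,8,12-trimethyltrideca-3,6,11-trien-1-yl]-2,8-dimethyl-2H-chromen-6-ol (CNP0155965.1)
Conditions: TBAF, AcOH, THF, 0 °C, degassed
Reagents that add atoms: none
Why: Fluoride-mediated cleavage of the aryl silyl ether, buffered with acetic acid, should free the phenol without affecting the tertiary allylic alcohol, the skipped diene or the chromene.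

**Compound list**
1 | geraniol | CC(C)=CCC/C(C)=C/CO | starting material
2 | (2S,3S)-2,3-epoxygeraniol | CC(C)=CCC[C@]1(C)O[C@H]1CO | intermediate
3 | (2R,3S)-3-methyl-3-(4-methylpent-3-en-1-yl)oxirane-2-carbaldehyde | CC(C)=CCC[C@]1(C)O[C@H]1C=O | intermediate
4 | (2S,3S)-2-methyl-2-(4-methylpent-3-en-1-yl)-3-vinyloxirane | CC(C)=CCC[C@]1(C)O[C@H]1C=C | intermediate
5 | (4S)-4,8-dimethylnona-1,7-dien-4-ol | CC(C)=CCC[C@](C)(O)CC=C | intermediate
6 | 2-methylhydroquinone | Cc1cc(O)ccc1O | starting material
7 | 4-[(tert-butyldimethylsilyl)oxy]-2-methylphenol | Cc1cc(O[Si](C)(C)C(C)(C)C)ccc1O | intermediate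
8 | 4-[(tert-butyldimethylsilyl)oxy]-2-(hydroxymethyl)-6-methylphenol (not isolated) | Cc1cc(O[Si](C)(C)C(C)(C)C)cc(CO)c1O | intermediate
9 | 5-[(tert-butyldimethylsilyl)oxy]-2-hydroxy-3-methylbenzaldehyde | Cc1cc(O[Si](C)(C)C(C)(C)C)cc(C=O)c1O | intermediate
10 | 4-[(tert-butyldimethylsilyl)oxy]-2-ethenyl-6-methylphenol | Cc1cc(O[Si](C)(C)C(C)(C)C)cc(C=C)c1O | intermediate
11 | geranyl acetate | CC(C)=CCC/C(C)=C/COC(C)=O | starting material
12 | (2E)-5-(3,3-dimethyloxiran-2-yl)-3-methylpent-2-en-1-yl acetate (racemic) | CC1(C)OC1CC/C(C)=C/COC(C)=O | intermediate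
13 | (2E)-6,7-dihydroxy-3,7-dimethyloct-2-en-1-yl acetate (racemic, not isolated) | CC(C)(O)C(O)CC/C(C)=C/COC(C)=O | intermediate
14 | (2E)-3-methyl-6-oxohex-2-en-1-yl acetate | O=CCC/C(C)=C/COC(C)=O | intermediate
15 | (2E)-3-methylhept-2-en-6-yn-1-yl acetate (not isolated) | C#CCC/C(C)=C/COC(C)=O | intermediate
16 | (2E)-3-methylhept-2-en-6-yn-1-ol | C#CCC/C(C)=C/CO | intermediate
17 | methyl (6E)-8-[(methoxycarbonyl)oxy]-6-methyloct-6-en-2-ynoate | COC(=O)C#CCC/C(C)=C/COC(=O)OC | intermediate
18 | methyl (6S)-6-{4-[(tert-butyldimethylsilyl)oxy]-2-ethenyl-6-methylphenoxy}-6-methyloct-7-en-2-ynoate | COC(=O)C#CCC[C@@](C)(C=C)Oc1c(C)cc(O[Si](C)(C)C(C)(C)C)cc1C=C | intermediate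
19 | methyl 5-[(2S)-6-[(tert-butyldimethylsilyl)oxy]-2,8-dimethyl-2H-chromen-2-yl]pent-2-ynoate | COC(=O)C#CCC[C@@]1(C)C=Cc2cc(O[Si](C)(C)C(C)(C)C)cc(C)c2O1 | intermediate
20 | methyl (2Z)-5-[(2S)-6-[(tert-butyldimethylsilyl)oxy]-2,8-dimethyl-2H-chromen-2-yl]-2-[(2E,4S)-4-hydroxy-4,8-dimethylnona-2,7-dien-1-yl]pent-2-enoate | CC(C)=CCC[C@](C)(O)/C=C/C/C(C(=O)OC)=C/CC[C@@]1(C)C=Cc2cc(O[Si](C)(C)C(C)(C)C)cc(C)c2O1 | intermediate
21 | (2Z,4E,6S)-2-{3-[(2S)-6-[(tert-butyldimethylsilyl)oxy]-2,8-dimethyl-2H-chromen-2-yl]propylidene}-6,10-dimethylundeca-4,9-diene-1,6-diol | CC(C)=CCC[C@](C)(O)/C=C/C/C(CO)=C/CC[C@@]1(C)C=Cc2cc(O[Si](C)(C)C(C)(C)C)cc(C)c2O1 | intermediate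
22 | primary methanesulfonate of 21 (not isolated) | CC(C)=CCC[C@](C)(O)/C=C/C/C(COS(C)(=O)=O)=C/CC[C@@]1(C)C=Cc2cc(O[Si](C)(C)C(C)(C)C)cc(C)c2O1 | intermediate
23 | (2S)-6-[(tert-butyldimethylsilyl)oxy]-2-[(3E,6E,8S)-8-hydroxy-4,8,12-trimethyltrideca-3,6,11-trien-1-yl]-2,8-dimethyl-2H-chromene | CC(C)=CCC[C@](C)(O)/C=C/C/C(C)=C/CC[C@@]1(C)C=Cc2cc(O[Si](C)(C)C(C)(C)C)cc(C)c2O1 | intermediate
24 | (2S)-2-[(3E,6E,8S)-8-hydroxy-4,8,12-trimethyltrideca-3,6,11-trien-1-yl]-2,8-dimethyl-2H-chromen-6-ol | CC(C)=CCC[C@](C)(O)/C=C/C/C(C)=C/CC[C@@]1(C)C=Cc2cc(O)cc(C)c2O1 | target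

**Step count and risks**

Total steps: 17. Longest linear sequence: 10 (steps 8–17, from geranyl acetate).

Steps most likely to fail:

1. Step 14. The cationic ruthenium catalyst may be sequestered as an η6-arene complex by the electron-rich ring. Oxidative cyclisation may also be slow because of the quaternary carbon next to the reacting allylic CH2, so that alkyne oligomerisation or bond formation at the β-alkyne carbon competes. Fallback, setting out from 19 and 4 and returning at 20: palladium-catalysed hydrostannation of 19 (Bu3SnH, Pd(PPh3)4, THF, 0 °C) should place tin on the ester-bearing carbon by cis addition and give methyl (2E)-5-[(2S)-6-[(tert-butyldimethylsilyl)oxy]-2,8-dimethyl-2H-chromen-2-yl]-2-(tributylstannyl)pent-2-enoate F1. Stille-type 1,4-coupling of F1 with vinyl epoxide 4 (Pd2(dba)3, AsPh3, DMF/H2O, rt; KF work-up) then forms the same C–C bond with opening of the epoxide and should give 20 directly.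

2. Step 12. The phenoxide may attack the unsubstituted allyl terminus and give the linear ether. Facial discrimination at the hindered terminus may be low with the ortho,ortho'-disubstituted phenol. The phenoxide may also add to the alkynoate in a conjugate sense. Fallback, setting out from 16 and 7 and returning at 19: MnO2 oxidation of 16 gives (2E)-3-methylhept-2-en-6-ynal F2. Condensation of F2 with phenol 7 (PhB(OH)2, AcOH, toluene, reflux; ortho-alkylation, dehydration to the o-quinone methide and oxa-6π electrocyclisation) gives racemic 2-(but-3-yn-1-yl)-6-[(tert-butyldimethylsilyl)oxy]-2,8-dimethyl-2H-chromene F3. LDA then ClCO2Me at −78 °C gives the racemic alkynoate F4, and preparative chiral-phase chromatography separates 19 from its (R)-enantiomer F5.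

3. Step 4. Hydride may be delivered to the terminal allyl carbon and give the internal alkene, or the π-allyl-palladium alkoxide may collapse by β-hydride elimination to carbonyl compounds. Fallback, setting out from 2 and returning at 5: Red-Al opening of the epoxy alcohol 2 at C2 (THF, 0 °C) gives (3S)-3,7-dimethyloct-6-ene-1,3-diol F6. Selective oxidation of the primary hydroxyl (TEMPO, PhI(OAc)2) gives (3S)-3-hydroxy-3,7-dimethyloct-6-enal F7, and Wittig methylenation of F7 (Ph3PCH3Br, NaHMDS, THF, −78 °C) gives 5.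

**Further compounds**
F1 | step 14 | methyl (2E)-5-[(2S)-6-[(tert-butyldimethylsilyl)oxy]-2,8-dimethyl-2H-chromen-2-yl]-2-(tributylstannyl)pent-2-enoate | CCCC[Sn](CCCC)(CCCC)/C(C(=O)OC)=C/CC[C@@]1(C)C=Cc2cc(O[Si](C)(C)C(C)(C)C)cc(C)c2O1
F2 | step 12 | (2E)-3-methylhept-2-en-6-ynal | C#CCC/C(C)=C/C=O
F3 | step 12 | racemic 2-(but-3-yn-1-yl)-6-[(tert-butyldimethylsilyl)oxy]-2,8-dimethyl-2H-chromene | C#CCCC1(C)C=Cc2cc(O[Si](C)(C)C(C)(C)C)cc(C)c2O1
F4 | step 12 | racemic methyl 5-{6-[(tert-butyldimethylsilyl)oxy]-2,8-dimethyl-2H-chromen-2-yl}pent-2-ynoate | COC(=O)C#CCCC1(C)C=Cc2cc(O[Si](C)(C)C(C)(C)C)cc(C)c2O1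
F5 | step 12 | methyl 5-[(2R)-6-[(tert-butyldimethylsilyl)oxy]-2,8-dimethyl-2H-chromen-2-yl]pent-2-ynoate | COC(=O)C#CCC[C@]1(C)C=Cc2cc(O[Si](C)(C)C(C)(C)C)cc(C)c2O1
F6 | step 4 | (3S)-3,7-dimethyloct-6-ene-1,3-diol | CC(C)=CCC[C@](C)(O)CCO
F7 | step 4 | (3S)-3-hydroxy-3,7-dimethyloct-6-enal | CC(C)=CCC[C@](C)(O)CC=O
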